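## Structural features

The target is a spiro[4.5]decene in which cyclopentane ring A (C1 to C5) and cyclohexene ring B (C5 to C10) share the all-carbon quaternary atom C5. Ring B holds the C7=C8 double bond with a methyl group on C8 and a 3-phenylpropanoate on the allylic carbon C9. C1 carries a two-carbon chain, C11 (with a methyl group) and C12, and C12 is the exocyclic alkene carbon of a (Z)-γ-ylidene-α-methylbutenolide.

There are five stereocentres: C1 (R), C4 (S) and C5 (S) are contiguous in ring A, C11 (S) stands next to C1 outside the ring, and C9 (S) lies across ring B. In relative terms the C1 chain and the C4 methyl are trans on ring A, C10 lies on the face of the C4 methyl, C6 on the face of the C1 chain, and the C9 oxygen sits on the face of ring B that C1 occupies.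

The fragile groups are the ylidene butenolide (base, nucleophiles, light), the C11–H that is allylic to it, and the allylic ester on C9 (ionisation, acyl cleavage); all three are therefore made late. The real difficulty is twofold: the quaternary C5 wedged between two tertiary stereocentres, and C11, which is created on a ring carbon whose two ring neighbours are both methylene groups at that stage, so that the substrate offers almost no bias.

The feature used by the key step is this: ring A with its trans C1 and C4 substituents is a p-menthane ring that has lost one ring carbon, and the two one-carbon arms on C5 (C6 and C10) correspond to the carbonyl carbon of a ketene and the terminus of an allyl group, the two ends that a ketene Claisen rearrangement joins.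

## Logic of the disconnections

**Butenolide.** 31 is cut at the exocyclic C12=C bond, through 30 and 29, to 26 and 28. This is the most fragile part and comes off first. The cut removes five carbons and the only alkene geometry. The forward aldol must not epimerise C11 of 26, and the elimination must end at the Z isomer.

**C12 oxidation level and the ester.** 26 is traced through 25 and 24 to 23, cutting the C9–O acyl bond. The ester is placed before the primary alcohol is freed, so the two hydroxyl groups never compete. The demand is a desilylation and an oxidation that spare an allylic ester.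

**C9–H.** 23 comes from 22 by cutting the C9–H bond. The enone is what the ring closure delivers. The forward step must bring hydride to the face of ring B on which C4 lies; a chiral reagent is used because the spiro ring gives no clear bias.

**Ring B.** 22 is opened at C7=C8 to 21, and C7 is then removed (C6–C7) through 20 to reach 19. In a 1,5-keto aldehyde only the six-membered aldol closure is possible, so ring B reduces to two arms on C5. The demand is a one-carbon homologation of a neopentyl aldehyde and an unmasking acid that spares the silyl ether.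

**The two arms.** 19 is related to 15 through 18 and 17: the C6 aldehyde comes from the morpholine amide and the C9 ketone from the methylidene carbon. The ketal in 18 ensures that the hydride reagent meets the amide only.

**Key disconnection.** 15 is cut at C5–C10 and C4–C5, through 14 and 13, to 9 and 12. This removes the quaternary centre and turns ring A back into a six-membered ring whose two stereocentres are already present. The demand is face selection at the planar C5 and a ketene that meets the amine before anything else.

**Allylic amine.** 12 is cut at its C–N bond to 10 and 11. The forward step must reduce the iminium faster than the amine adds in conjugate fashion.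

**Diazo group.** 9 comes from 7 through 8 (C=N2 bond). Activation must take place at the methylene, not at the methyl-bearing methine, so that the future C4 is not epimerised.

**Side chain.** 7 is traced through 6 and 5 (via 4) to 3, cutting C12–O and C11–H. A bulky, acid-stable tert-butyldiphenylsilyl group is chosen because it must survive step 12 and is meant to shield one face in step 7. C11 has to be set by the catalyst, and the ring ketone is carried through as a borate and restored.

**Chiral pool.** 3 comes from 1 through 2 (C–H bonds at the enone). The protonation must give the trans isomer; the ring stereocentre of 1 becomes C1.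

**Silyloxyfuran.** 28 comes from 27 by O-silylation (O–Si bond).

## Other disconnections considered

**Alternative 1:** The cut is C9–C10 together with C4–C5, leading back to the open-chain cyclobutane A1. In the forward step AgOTf ionises the acid chloride of A1, the methylidene carbon C10 attacks the acylium carbon C9, and the C5 cation so formed pulls C4 over from C1 with loss of the silyl group, giving the spiro ene-dione A2.
- In its favour: one cationic cascade closes ring B, expands the four-membered ring to ring A and makes the quaternary centre. A2 has ring B complete with the C7=C8 alkene, the C8 methyl and oxygen on C9. On ring B this is better than the chosen plan, which spends steps 8 to 12 on it.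
- Against it: the configuration of C5 relative to C4 depends on which face of the ring B cation accepts the migrating carbon, and on C4 migrating in preference to C2; nothing rigid controls either. The Z-enoyl cation may lose its geometry or collapse to a vinylketene.
- Against it also: A2 holds C1 as a ketone next to the quaternary C5, so C1 and C11 would have to be set afterwards on a neopentyl-type carbonyl. In the chosen plan C1 and C4 come from 1 and are never at risk.
- Comparison: mechanistically both plans rest on a 1,2-shift that changes ring size and are equal in concept. Alternative 1 would be shorter to the spirocycle but longer and less secure after it.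

**Alternative 2:** The cut is C1–C5 plus a temporary C6–C11 bond, leading back to the enone A3. In the forward step irradiation of A3 would give the intramolecular enone–alkene [2+2] adduct A4, which contains ring A, C5 and a cis-fused cyclobutane.
- In its favour: ring A and the quaternary centre form in one step from an open chain with a single stereocentre, and the tether length fixes the regiochemistry. C11 and C12 are already attached to C1, with C12 as an ester. On this point it is better than the chosen plan (no hydroboration, no protecting group on C12). C1 is tied to C5 by the cis ring fusion, which is equal in reliability to taking C1 from 1.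
- Against it: the face selectivity at C5 rests on the one C4 stereocentre in a flexible tether. The C6–C11 bond must then be broken reductively, which turns C11 into an ester α-carbon whose configuration is set by protonation and can equilibrate.
- Against it also: ring B emerges with its carbonyl on C7, so the C8 methyl, the C7=C8 alkene and the C9 oxygen all need a transposition sequence that the aldol closure of the chosen plan delivers directly.
- Comparison: fewer steps to ring A, more to a correctly functionalised ring B; overall it is judged longer.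

**Alternative 3:** The cut is C5–C6 with C8 reconnected to the oxygen on C1, leading back to the fused vinyl dihydropyran A5. In the forward step heating A5 would bring about a [3,3] shift through a boat-like array, forming C5–C6, breaking C8–O and giving the spiro ketone A6.
- In its favour: the configuration of C5 would be relayed from C8 and C9 by a suprafacial shift. That is a firmer source of control than the steric face selection of step 7, and on this point the alternative is better. A6 also has ring B complete with the protected C9 oxygen in the right configuration, which is better in ring B step count.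
- Against it: A5 has three stereocentres, including a tertiary allylic ether carbon, and a fully substituted cyclic enol ether. Its synthesis would be a project of its own and it would be acid-labile. A boat transition state that forms a quaternary carbon needs high temperature.
- Against it also: as in Alternative 1, A6 has only a ketone at C1, so C1 and C11 remain to be set next to the quaternary centre.
- Comparison: the gain in ring B is paid back at the side chain, which is where the chosen plan is strongest.

Key step: step 7

Remark on the chemistry: the oxygen introduced on the side chain sits on C12, and C11 is the methyl-bearing stereocentre created with it; a plain borane would not control C11, so a chiral copper hydride catalyst is used.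

Assumption: in step 2 the (R)-antipode of DTBM-SEGPHOS is taken to give the 11S configuration; the alkene has almost no bias of its own, so the (S)-antipode is used instead if a trial with both shows the opposite sense.

## Route

Step 1
Reactants: 1 (S)-(+)-carvone
Product: 3 (2S,5S)-2-methyl-5-(prop-1-en-2-yl)cyclohexan-1-one (trans-dihydrocarvone), via lithium enolate 2 (not isolated)
Conditions: LiBH(s-Bu)3 (1.1 equiv), THF, −78 °C; then aq. NH4Cl, −78 °C to rt
Reagents that add atoms: LiBH(s-Bu)3, [Li+].CCC(C)[BH-](C(C)CC)C(C)CC (lithium of 2 only; 3 receives hydrogen only)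
Why: Conjugate reduction of a β-unsubstituted enone by a hindered borohydride; enolate 2 is protonated axially so that the methyl group becomes equatorial and trans to the isopropenyl group, which is also the thermodynamic isomer, and any cis epimer is removed by chromatography; the ring stereocentre of 1 (future C1) is not touched.

Step 2
Reactants: 3 trans-dihydrocarvone
Product: 5 (2S,5S)-5-[(2S)-1-hydroxypropan-2-yl]-2-methylcyclohexan-1-ol (both carbinol epimers), via bis(pinacolboryl) intermediate 4 (not isolated)
Conditions: CuCl (5 mol %), (R)-DTBM-SEGPHOS (5.5 mol %), KOtBu (10 mol %), HBpin (3 equiv), THF, rt; then NaBO3·4H2O, THF/H2O, rt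
Reagents that add atoms: sodium perborate, [Na+].[O-]OB=O (oxygen on C12); pinacolborane, CC1(C)OBOC1(C)C (boron of 4 only)
Why: Copper hydride catalysed anti-Markovnikov hydroboration of a 1,1-disubstituted alkene followed by C–B oxidation; the bulky bisphosphine decides the face of the hydrocupration by telling the methyl group from the ring, and so sets C11 under catalyst control; the ketone is hydroborated at the same time, which protects it, and its carbinol centre is removed again in step 4.

Step 3
Reactants: 5 diol
Product: 6 (2S,5S)-5-[(2S)-1-(tert-butyldiphenylsilyloxy)propan-2-yl]-2-methylcyclohexan-1-ol (both carbinol epimers)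
Conditions: TBDPSCl (1.05 equiv), imidazole, CH2Cl2, 0 °C
Reagents that add atoms: tert-butyl(chloro)diphenylsilane, CC(C)(C)[Si](Cl)(c1ccccc1)c2ccccc2
Why: Silylation with a bulky chlorosilane takes the primary hydroxyl group and leaves the secondary one; the tert-butyldiphenylsilyl group is chosen because it survives the aqueous acid of step 12 and adds bulk to the C1 side chain for step 7.

Step 4
Reactants: 6 silyl ether alcohol
Product: 7 (2S,5S)-5-[(2S)-1-(tert-butyldiphenylsilyloxy)propan-2-yl]-2-methylcyclohexan-1-one
Conditions: Dess–Martin periodinane, CH2Cl2, rt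
Reagents that add atoms: none
Why: Dess–Martin oxidation of a secondary alcohol under neutral, non-enolising conditions, so both carbinol epimers converge on one ketone and the trans methyl group next to the carbonyl is not disturbed.

Step 5
Reactants: 7 silyloxy ketone
Product: 9 (3R,6S)-3-[(2S)-1-(tert-butyldiphenylsilyloxy)propan-2-yl]-2-diazo-6-methylcyclohexan-1-one, via trifluoroacetyl ketone 8 (not isolated)
Conditions: LiN(SiMe3)2, THF, −78 °C; CF3CO2CH2CF3, −78 °C; 5% aq. HCl work-up; then MsN3, Et3N, H2O (1 equiv), MeCN, rt
Reagents that add atoms: methanesulfonyl azide, CS(=O)(=O)N=[N+]=[N-] (the two diazo nitrogens of 9); 2,2,2-trifluoroethyl trifluoroacetate, O=C(OCC(F)(F)F)C(F)(F)F (trifluoroacetyl group of 8 only)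
Why: Kinetic enolisation at the methylene and Claisen-type trifluoroacetylation, then deacylative (Regitz-type) diazo transfer; no equilibrating base reaches the methyl-bearing methine, so the future C4 keeps its trans configuration.

Step 6
Reactants: 10 2-ethylacrolein; 11 morpholine
Product: 12 4-(2-methylidenebutyl)morpholine
Conditions: NaBH(OAc)3 (1.4 equiv), AcOH (1 equiv), ClCH2CH2Cl, 0 °C to rt
Reagents that add atoms: none
Why: Reductive amination; the conjugated iminium ion is reduced at carbon 1 by the mild acetoxyborohydride and the reversible conjugate addition of the amine is drained through it; no stereocentre is formed.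

Step 7
Reactants: 9 diazo ketone; 12 allylic morpholine
Product: 15 [(1R,2S,5R)-2-methyl-1-(2-methylidenebutyl)-5-[(2S)-1-(tert-butyldiphenylsilyloxy)propan-2-yl]cyclopentyl](morpholin-4-yl)methanone, via ketene 13 (not isolated), via acyl ammonium enolate 14 (not isolated)
Conditions: 12 (3 equiv), blue LEDs (440 nm), CH2Cl2, −20 °C; then Yb(OTf)3 (20 mol %), −20 °C to rt
Reagents that add atoms: none
Why: Proposed new method: light excites the diazo ketone 9, which is locked s-cis by the ring, N2 leaves and C4 shifts from the carbonyl carbon to the diazo carbon in a concerted 1,2-shift with retention (Wolff rearrangement), so the cyclohexanone contracts to ring A and the old carbonyl carbon becomes the ketene carbon C6 of 13. The amine 12 adds through nitrogen to C6 in the plane of the ketene, Yb(OTf)3 on oxygen holds the acyl ammonium enolate 14, and a chair-like array C5–C6–N–CH2–C(Et)=CH2 then forms C5–C10 by a [3,3] shift (zwitterionic ketene Claisen rearrangement). The closest known reactions are the photochemical ring contraction of 2-diazocyclohexanones and the Lewis acid catalysed Claisen rearrangement of ketenes with allylic morpholines (Bellus–Claisen type); what is new is their union in one flask and the use of a fully substituted dialkylketene. Ring A is closed by ring contraction through the 1,2-shift that makes C4–C5, not by a cyclisation, and the six-membered array of the [3,3] shift exists only in the transition state. The one new stereocentre, C5, is controlled by the side chain on C1: the branched silyloxypropyl group covers its own face of the planar enolate carbon, so the allyl terminus should arrive on the face of the small C4 methyl, as the target requires, while C1, C4 and C11 are not touched. The step needs rearrangement to win over capture of a carbene by the amine (ammonium ylide and [2,3] shift), which the concerted, metal-free photolysis of a cyclic diazo ketone should secure, and it needs the ketene to meet 12 before it dimerises, which the excess of 12 and the low temperature serve.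

Step 8
Reactants: 15 morpholine amide
Product: 17 [(1R,2S,5R)-2-methyl-1-(2-oxobutyl)-5-[(2S)-1-(tert-butyldiphenylsilyloxy)propan-2-yl]cyclopentyl](morpholin-4-yl)methanone, via ozonide 16 (not isolated)
Conditions: O3, CH2Cl2, −78 °C; then PPh3, −78 °C to rt
Reagents that add atoms: ozone, [O-][O+]=O
Why: Ozonolysis of the only alkene gives the ethyl ketone that holds C8, C9 and the C8 methyl; the tertiary amide and the silyl ether are inert to ozone at low temperature when the ozone dose is limited.

Step 9
Reactants: 17 keto amide
Product: 18 [(1R,2S,5R)-1-[(2-ethyl-1,3-dioxolan-2-yl)methyl]-2-methyl-5-[(2S)-1-(tert-butyldiphenylsilyloxy)propan-2-yl]cyclopentyl](morpholin-4-yl)methanone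
Conditions: (Me3SiOCH2)2, Me3SiOTf (5 mol %), CH2Cl2, −78 to −20 °C
Reagents that add atoms: 1,2-bis(trimethylsilyloxy)ethane, C[Si](C)(C)OCCO[Si](C)(C)C
Why: Aprotic ketalisation with a bis-silyl ether under silyl triflate catalysis; it masks the ketone for the hydride and ylide steps, spares the silyl ether, and comes off in step 12 at no extra cost.

Step 10
Reactants: 18 ketal amide
Product: 19 (1R,2S,5R)-1-[(2-ethyl-1,3-dioxolan-2-yl)methyl]-2-methyl-5-[(2S)-1-(tert-butyldiphenylsilyloxy)propan-2-yl]cyclopentane-1-carbaldehyde
Conditions: Cp2Zr(H)Cl (2 equiv), THF, rt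
Reagents that add atoms: none
Why: Reduction of a tertiary amide to the aldehyde by the zirconocene hydride chloride, which stops at the aldehyde level because the C–N bond is cleaved only on aqueous work-up; morpholine amides behave like N-methoxy-N-methyl amides here, and no alkene or ketone is left to compete.

Step 11
Reactants: 19 aldehyde
Product: 20 2-ethyl-2-{[(1R,2S,5R)-1-(2-methoxyethenyl)-2-methyl-5-[(2S)-1-(tert-butyldiphenylsilyloxy)propan-2-yl]cyclopentyl]methyl}-1,3-dioxolane (E and Z)
Conditions: [Ph3PCH2OMe]Cl, KOtBu, THF, 0 °C to rt
Reagents that add atoms: (methoxymethyl)triphenylphosphonium chloride, COC[P+](c1ccccc1)(c2ccccc2)c3ccccc3.[Cl-]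
Why: Wittig alkoxymethylenation, which tolerates neopentyl aldehydes; the aldehyde has no α-hydrogen, so nothing can epimerise, and the enol ether geometry is irrelevant.

Step 12
Reactants: 20 enol ether
Product: 22 (1R,4S,5S)-1-[(2S)-1-(tert-butyldiphenylsilyloxy)propan-2-yl]-4,8-dimethylspiro[4.5]dec-7-en-9-one, via keto aldehyde 21 (not isolated)
Conditions: 1 M aq. HCl, THF, rt; then piperidine (0.3 equiv), AcOH (0.3 equiv), toluene, 80 °C
Reagents that add atoms: water, O (carbonyl oxygen on C9)
Why: Acid hydrolysis frees the C7 aldehyde and the C9 ketone together, and the intramolecular aldol condensation then joins C8 to C7 (6-enolendo-exo-trig) and dehydrates to the conjugated enone; the other conceivable aldol closures would give four-membered rings, so ring B is the only outcome, and no stereocentre is formed.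

Step 13
Reactants: 22 spiro enone
Product: 23 (1R,4S,5S,9S)-1-[(2S)-1-(tert-butyldiphenylsilyloxy)propan-2-yl]-4,8-dimethylspiro[4.5]dec-7-en-9-ol
Conditions: (R)-2-methyl-CBS-oxazaborolidine (0.5 equiv), BH3·SMe2 (0.7 equiv), THF, −30 °C
Reagents that add atoms: none
Why: Corey–Bakshi–Shibata reduction; the α-methyl alkene side of the ketone acts as the large group and the C10 methylene as the small one, so the (R)-catalyst should deliver hydride to the face that gives the 9S alcohol, under reagent control where the spiro ring offers little bias of its own.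

Step 14
Reactants: 23 allylic alcohol
Product: 24 (1R,4S,5S,9S)-1-[(2S)-1-(tert-butyldiphenylsilyloxy)propan-2-yl]-4,8-dimethylspiro[4.5]dec-7-en-9-yl 3-phenylpropanoate
Conditions: PhCH2CH2COCl, Et3N, DMAP (cat.), CH2Cl2, 0 °C
Reagents that add atoms: 3-phenylpropanoyl chloride, O=C(Cl)CCc1ccccc1
Why: Acylation of a secondary alcohol under nucleophilic catalysis; the C–O bond at C9 is not broken, so the configuration is kept.

Step 15
Reactants: 24 ester
Product: 25 (1R,4S,5S,9S)-1-[(2S)-1-hydroxypropan-2-yl]-4,8-dimethylspiro[4.5]dec-7-en-9-yl 3-phenylpropanoate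
Conditions: HF·pyridine, pyridine/THF, 0 °C to rt
Reagents that add atoms: none
Why: Fluoride cleavage of the silyl ether under buffered, weakly acidic conditions that neither hydrolyse nor ionise the allylic ester.

Step 16
Reactants: 25 primary alcohol
Product: 26 (1R,4S,5S,9S)-4,8-dimethyl-1-[(2S)-1-oxopropan-2-yl]spiro[4.5]dec-7-en-9-yl 3-phenylpropanoate
Conditions: Dess–Martin periodinane, CH2Cl2, 0 °C to rt
Reagents that add atoms: none
Why: Dess–Martin oxidation to the aldehyde without base, so the stereocentre C11 next to the new carbonyl is kept; the aldehyde is used at once.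

Step 17
Reactants: 27 3-methylfuran-2(5H)-one
Product: 28 tert-butyldimethyl[(3-methylfuran-2-yl)oxy]silane
Conditions: TBSOTf, Et3N, CH2Cl2, 0 °C
Reagents that add atoms: tert-butyldimethylsilyl trifluoromethanesulfonate, CC(C)(C)[Si](C)(C)OS(=O)(=O)C(F)(F)F
Why: Soft enolisation and O-silylation of the butenolide give the aromatic 2-silyloxyfuran, the usual dienolate equivalent for γ-selective aldol reactions.

Step 18
Reactants: 26 aldehyde; 28 silyloxyfuran
Product: 29 (1R,4S,5S,9S)-1-[(2S)-1-hydroxy-1-(4-methyl-5-oxo-2,5-dihydrofuran-2-yl)propan-2-yl]-4,8-dimethylspiro[4.5]dec-7-en-9-yl 3-phenylpropanoate (diastereomers at the two new centres)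
Conditions: BF3·OEt2 (1.1 equiv), CH2Cl2, −78 °C
Reagents that add atoms: none
Why: Vinylogous Mukaiyama aldol reaction; the furan attacks through its carbon 5, so the butenolide is joined at its γ-carbon to C12; the low temperature and the absence of base protect C11, and the two new centres are destroyed in step 19.

Step 19
Reactants: 29 aldol adduct
Product: 31 target (1R,4S,5S,9S)-4,8-dimethyl-1-[(2S)-1-[(2Z)-4-methyl-5-oxofuran-2(5H)-ylidene]propan-2-yl]spiro[4.5]dec-7-en-9-yl 3-phenylpropanoate, via mesylate 30 (not isolated)
Conditions: MsCl, Et3N, CH2Cl2, −20 °C; then DBU (1.5 equiv), −20 to 0 °C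
Reagents that add atoms: methanesulfonyl chloride, CS(=O)(=O)Cl (mesyl group of 30 only; nothing stays in 31)
Why: Mesylation and E1cB elimination through the furanolate formed by removal of the acidic γ-hydrogen; the Z-ylidene butenolide is the more stable isomer, and short exposure to base at low temperature is meant to leave C11 and the allylic ester alone.

## Compound list

1 | (S)-(+)-carvone, (5S)-2-methyl-5-(prop-1-en-2-yl)cyclohex-2-en-1-one | CC1=CC[C@@H](CC1=O)C(C)=C | starting material
2 | lithium (5S)-2-methyl-5-(prop-1-en-2-yl)cyclohex-1-en-1-olate | [Li]OC1=C(C)CC[C@@H](C1)C(C)=C | intermediate (not isolated)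
3 | (2S,5S)-2-methyl-5-(prop-1-en-2-yl)cyclohexan-1-one (trans-dihydrocarvone) | C[C@H]1CC[C@@H](CC1=O)C(C)=C | intermediate
4 | bis(pinacolboryl) derivative of 5: pinacolboryl on C12 and pinacol borate on the ring oxygen (carbinol epimers) | C[C@H]1CC[C@@H](CC1OB2OC(C)(C)C(C)(C)O2)[C@H](C)CB3OC(C)(C)C(C)(C)O3 | intermediate (not isolated)
5 | (2S,5S)-5-[(2S)-1-hydroxypropan-2-yl]-2-methylcyclohexan-1-ol (carbinol epimers) | C[C@H]1CC[C@@H](CC1O)[C@H](C)CO | intermediate
6 | (2S,5S)-5-[(2S)-1-(tert-butyldiphenylsilyloxy)propan-2-yl]-2-methylcyclohexan-1-ol (carbinol epimers) | C[C@H]1CC[C@@H](CC1O)[C@H](C)CO[Si](c2ccccc2)(c3ccccc3)C(C)(C)C | intermediate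
7 | (2S,5S)-5-[(2S)-1-(tert-butyldiphenylsilyloxy)propan-2-yl]-2-methylcyclohexan-1-one | C[C@H]1CC[C@@H](CC1=O)[C@H](C)CO[Si](c2ccccc2)(c3ccccc3)C(C)(C)C | intermediate
8 | (3R,6S)-3-[(2S)-1-(tert-butyldiphenylsilyloxy)propan-2-yl]-6-methyl-2-(trifluoroacetyl)cyclohexan-1-one (carbon 2 unassigned, largely enolised) | C[C@H]1CC[C@@H](C(C(=O)C(F)(F)F)C1=O)[C@H](C)CO[Si](c2ccccc2)(c3ccccc3)C(C)(C)C | intermediate (not isolated)
9 | (3R,6S)-3-[(2S)-1-(tert-butyldiphenylsilyloxy)propan-2-yl]-2-diazo-6-methylcyclohexan-1-one | C[C@H]1CC[C@@H](C(=[N+]=[N-])C1=O)[C@H](C)CO[Si](c2ccccc2)(c3ccccc3)C(C)(C)C | intermediate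
10 | 2-ethylacrolein (2-methylidenebutanal) | CCC(=C)C=O | starting material
11 | morpholine | C1COCCN1 | starting material
12 | 4-(2-methylidenebutyl)morpholine | C=C(CC)CN1CCOCC1 | intermediate
13 | [(2S,5R)-2-methyl-5-[(2S)-1-(tert-butyldiphenylsilyloxy)propan-2-yl]cyclopentylidene]methanone (ketene) | O=C=C1[C@@H](C)CC[C@@H]1[C@H](C)CO[Si](c2ccccc2)(c3ccccc3)C(C)(C)C | intermediate (not isolated)
14 | acyl ammonium enolate from 13 and 12 (zwitterion; nitrogen carries the 2-methylidenebutyl group) | [O-]C(=C1[C@@H](C)CC[C@@H]1[C@H](C)CO[Si](c2ccccc2)(c3ccccc3)C(C)(C)C)[N+]4(CC(=C)CC)CCOCC4 | intermediate (not isolated)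
15 | [(1R,2S,5R)-2-methyl-1-(2-methylidenebutyl)-5-[(2S)-1-(tert-butyldiphenylsilyloxy)propan-2-yl]cyclopentyl](morpholin-4-yl)methanone | CC(C)(C)[Si](c1ccccc1)(c2ccccc2)OC[C@@H](C)[C@H]3CC[C@H](C)[C@@]3(CC(=C)CC)C(=O)N4CCOCC4 | intermediate
16 | ozonide of 15 (3-ethyl-1,2,4-trioxolan-3-ylmethyl arm on C5) | CC(C)(C)[Si](c1ccccc1)(c2ccccc2)OC[C@@H](C)[C@H]3CC[C@H](C)[C@@]3(CC5(CC)OCOO5)C(=O)N4CCOCC4 | intermediate (not isolated)
17 | [(1R,2S,5R)-2-methyl-1-(2-oxobutyl)-5-[(2S)-1-(tert-butyldiphenylsilyloxy)propan-2-yl]cyclopentyl](morpholin-4-yl)methanone | CC(C)(C)[Si](c1ccccc1)(c2ccccc2)OC[C@@H](C)[C@H]3CC[C@H](C)[C@@]3(CC(=O)CC)C(=O)N4CCOCC4 | intermediate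
18 | [(1R,2S,5R)-1-[(2-ethyl-1,3-dioxolan-2-yl)methyl]-2-methyl-5-[(2S)-1-(tert-butyldiphenylsilyloxy)propan-2-yl]cyclopentyl](morpholin-4-yl)methanone | CC(C)(C)[Si](c1ccccc1)(c2ccccc2)OC[C@@H](C)[C@H]3CC[C@H](C)[C@@]3(CC5(CC)OCCO5)C(=O)N4CCOCC4 | intermediate
19 | (1R,2S,5R)-1-[(2-ethyl-1,3-dioxolan-2-yl)methyl]-2-methyl-5-[(2S)-1-(tert-butyldiphenylsilyloxy)propan-2-yl]cyclopentane-1-carbaldehyde | CC(C)(C)[Si](c1ccccc1)(c2ccccc2)OC[C@@H](C)[C@H]3CC[C@H](C)[C@@]3(CC4(CC)OCCO4)C=O | intermediate
20 | 2-ethyl-2-{[(1R,2S,5R)-1-(2-methoxyethenyl)-2-methyl-5-[(2S)-1-(tert-butyldiphenylsilyloxy)propan-2-yl]cyclopentyl]methyl}-1,3-dioxolane (E and Z) | CC(C)(C)[Si](c1ccccc1)(c2ccccc2)OC[C@@H](C)[C@H]3CC[C@H](C)[C@@]3(CC4(CC)OCCO4)C=COC | intermediate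
21 | 2-[(1S,2S,5R)-2-methyl-1-(2-oxobutyl)-5-[(2S)-1-(tert-butyldiphenylsilyloxy)propan-2-yl]cyclopentyl]acetaldehyde | CC(C)(C)[Si](c1ccccc1)(c2ccccc2)OC[C@@H](C)[C@H]3CC[C@H](C)[C@@]3(CC(=O)CC)CC=O | intermediate (not isolated)
22 | (1R,4S,5S)-1-[(2S)-1-(tert-butyldiphenylsilyloxy)propan-2-yl]-4,8-dimethylspiro[4.5]dec-7-en-9-one | CC(C)(C)[Si](c1ccccc1)(c2ccccc2)OC[C@@H](C)[C@H]3CC[C@H](C)[C@@]34CC=C(C)C(=O)C4 | intermediate
23 | (1R,4S,5S,9S)-1-[(2S)-1-(tert-butyldiphenylsilyloxy)propan-2-yl]-4,8-dimethylspiro[4.5]dec-7-en-9-ol | CC(C)(C)[Si](c1ccccc1)(c2ccccc2)OC[C@@H](C)[C@H]3CC[C@H](C)[C@@]34CC=C(C)[C@@H](O)C4 | intermediate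
24 | (1R,4S,5S,9S)-1-[(2S)-1-(tert-butyldiphenylsilyloxy)propan-2-yl]-4,8-dimethylspiro[4.5]dec-7-en-9-yl 3-phenylpropanoate | CC(C)(C)[Si](c1ccccc1)(c2ccccc2)OC[C@@H](C)[C@H]3CC[C@H](C)[C@@]34CC=C(C)[C@@H](OC(=O)CCc5ccccc5)C4 | intermediate
25 | (1R,4S,5S,9S)-1-[(2S)-1-hydroxypropan-2-yl]-4,8-dimethylspiro[4.5]dec-7-en-9-yl 3-phenylpropanoate | OC[C@@H](C)[C@H]1CC[C@H](C)[C@@]12CC=C(C)[C@@H](OC(=O)CCc3ccccc3)C2 | intermediate
26 | (1R,4S,5S,9S)-4,8-dimethyl-1-[(2S)-1-oxopropan-2-yl]spiro[4.5]dec-7-en-9-yl 3-phenylpropanoate | O=C[C@@H](C)[C@H]1CC[C@H](C)[C@@]12CC=C(C)[C@@H](OC(=O)CCc3ccccc3)C2 | intermediate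
27 | 3-methylfuran-2(5H)-one | CC1=CCOC1=O | starting material
28 | tert-butyldimethyl[(3-methylfuran-2-yl)oxy]silane | Cc1ccoc1O[Si](C)(C)C(C)(C)C | intermediate
29 | (1R,4S,5S,9S)-1-[(2S)-1-hydroxy-1-(4-methyl-5-oxo-2,5-dihydrofuran-2-yl)propan-2-yl]-4,8-dimethylspiro[4.5]dec-7-en-9-yl 3-phenylpropanoate (diastereomers at carbinol and lactone carbons) | CC1=CC(OC1=O)C(O)[C@@H](C)[C@H]2CC[C@H](C)[C@@]23CC=C(C)[C@@H](OC(=O)CCc4ccccc4)C3 | intermediate
30 | methanesulfonate of 29 | CC1=CC(OC1=O)C(OS(C)(=O)=O)[C@@H](C)[C@H]2CC[C@H](C)[C@@]23CC=C(C)[C@@H](OC(=O)CCc4ccccc4)C3 | intermediate (not isolated)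
31 | (1R,4S,5S,9S)-4,8-dimethyl-1-[(2S)-1-[(2Z)-4-methyl-5-oxofuran-2(5H)-ylidene]propan-2-yl]spiro[4.5]dec-7-en-9-yl 3-phenylpropanoate (CNP0260277.1) | CC1=C/C(=C/[C@@H](C)[C@H]2CC[C@H](C)[C@@]23CC=C(C)[C@@H](OC(=O)CCc2ccccc2)C3)OC1=O | target

## Step count and least certain steps

Total: 19 steps. Longest linear sequence: 17 steps (steps 1 to 5, 7 to 16, 18 and 19); steps 6 and 17 are side branches.

**Step 7 (key step).**
- What may go wrong: capture of the hindered dialkylketene by the tertiary amine may be slow or reversible, so that the ketene is lost by dimerisation or by reaction with unchanged diazo ketone. Face selection at C5 may be weak, because it rests only on the difference in size between a methyl group and a branched chain. Some carbene may escape the concerted path and be trapped by the amine.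
- Fallback (known chemistry), from 9 back to 19: photolysis of 9 in methanol (Wolff rearrangement with capture by the alcohol) should give the ring-contracted methyl ester F1 as a mixture at C5. Deprotonation with LiN(i-Pr)2 and alkylation of the ester enolate with 2-(bromomethyl)but-1-ene should give the quaternary ester F2, the halide approaching anti to the C1 side chain for the same steric reason. Cleavage of the methylidene group (OsO4 cat., NaIO4, 2,6-lutidine) gives the keto ester F3, ketalisation as in step 9 gives the ketal ester F4, and i-Bu2AlH at −78 °C takes the hindered ester to aldehyde 19.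

**Step 2.**
- What may go wrong: the catalyst may discriminate poorly between the methyl group and the ring in the hydrocupration, or show the opposite sense to the one assumed, and the borate formed from the ketone may slow the catalyst.
- Fallback, from 3 back to 7: allylic hydroxylation of the isopropenyl methyl group (SeO2 cat., t-BuOOH, CH2Cl2) gives the allylic alcohol F5. Hydroxyl-directed asymmetric hydrogenation with Ru(OAc)2(BINAP), its antipode chosen in a trial as for step 2, gives the hydroxy ketone F6 without touching the ketone. TBDPSCl and imidazole then give 7, so steps 2 to 4 are bypassed.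

**Step 10.**
- What may go wrong: hydride delivery to the amide carbonyl, which sits on a quaternary carbon between two substituted carbons, may be incomplete, or reduction may run on to the amine.
- Fallback, from 18 back to 19: LiNH2BH3 (from BH3·NH3 and LiN(i-Pr)2), a small and strong reagent, reduces the amide to the primary alcohol F7, and Dess–Martin oxidation gives 19.

**Step 13.**
- What may go wrong: the intrinsic facial bias of the spiro enone may oppose the catalyst, which would erode the selectivity at C9.
- Fallback, from 22 back to 24: reduction with the (S)-catalyst (or with LiBH(s-Bu)3 if substrate control proves strong) is aimed at the 9R alcohol F8. Mitsunobu esterification with 3-phenylpropanoic acid (PPh3, DIAD) then installs the ester with inversion and gives 24 directly, replacing steps 13 and 14.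

**Step 19.**
- What may go wrong: the base may remove the C11 hydrogen of the product, which is allylic to the ylidene butenolide, causing epimerisation or migration of the double bond, and the elimination may give an E/Z mixture.
- Fallback, from 26 and 27 back to 31: radical bromination of 27 (NBS, CCl4, light) gives the bromobutenolide F9, and PPh3 converts it into the phosphonium salt F10. Wittig reaction of the ylide from F10 (Et3N, CH2Cl2, 0 °C) with aldehyde 26 forms the C12=C bond directly, without a β-elimination step, and gives 31, the Z isomer being the more stable one.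

## Further compounds

F1 | step 7 | methyl (2S,5R)-2-methyl-5-[(2S)-1-(tert-butyldiphenylsilyloxy)propan-2-yl]cyclopentane-1-carboxylate (epimers at carbon 1) | COC(=O)C1[C@@H](C)CC[C@@H]1[C@H](C)CO[Si](c2ccccc2)(c3ccccc3)C(C)(C)C
F2 | step 7 | methyl (1R,2S,5R)-2-methyl-1-(2-methylidenebutyl)-5-[(2S)-1-(tert-butyldiphenylsilyloxy)propan-2-yl]cyclopentane-1-carboxylate | CC(C)(C)[Si](c1ccccc1)(c2ccccc2)OC[C@@H](C)[C@H]3CC[C@H](C)[C@@]3(CC(=C)CC)C(=O)OC
F3 | step 7 | methyl (1R,2S,5R)-2-methyl-1-(2-oxobutyl)-5-[(2S)-1-(tert-butyldiphenylsilyloxy)propan-2-yl]cyclopentane-1-carboxylate | CC(C)(C)[Si](c1ccccc1)(c2ccccc2)OC[C@@H](C)[C@H]3CC[C@H](C)[C@@]3(CC(=O)CC)C(=O)OC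
F4 | step 7 | methyl (1R,2S,5R)-1-[(2-ethyl-1,3-dioxolan-2-yl)methyl]-2-methyl-5-[(2S)-1-(tert-butyldiphenylsilyloxy)propan-2-yl]cyclopentane-1-carboxylate | CC(C)(C)[Si](c1ccccc1)(c2ccccc2)OC[C@@H](C)[C@H]3CC[C@H](C)[C@@]3(CC4(CC)OCCO4)C(=O)OC
F5 | step 2 | (2S,5S)-5-(3-hydroxyprop-1-en-2-yl)-2-methylcyclohexan-1-one | C[C@H]1CC[C@@H](CC1=O)C(=C)CO
F6 | step 2 | (2S,5S)-5-[(2S)-1-hydroxypropan-2-yl]-2-methylcyclohexan-1-one | C[C@H]1CC[C@@H](CC1=O)[C@H](C)CO
F7 | step 10 | [(1R,2S,5R)-1-[(2-ethyl-1,3-dioxolan-2-yl)methyl]-2-methyl-5-[(2S)-1-(tert-butyldiphenylsilyloxy)propan-2-yl]cyclopentyl]methanol | CC(C)(C)[Si](c1ccccc1)(c2ccccc2)OC[C@@H](C)[C@H]3CC[C@H](C)[C@@]3(CC4(CC)OCCO4)CO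
F8 | step 13 | (1R,4S,5S,9R)-1-[(2S)-1-(tert-butyldiphenylsilyloxy)propan-2-yl]-4,8-dimethylspiro[4.5]dec-7-en-9-ol | CC(C)(C)[Si](c1ccccc1)(c2ccccc2)OC[C@@H](C)[C@H]3CC[C@H](C)[C@@]34CC=C(C)[C@H](O)C4
F9 | step 19 | 5-bromo-3-methylfuran-2(5H)-one | CC1=CC(Br)OC1=O
F10 | step 19 | (4-methyl-5-oxo-2,5-dihydrofuran-2-yl)triphenylphosphonium bromide | CC1=CC(OC1=O)[P+](c2ccccc2)(c3ccccc3)c4ccccc4.[Br-]
A1 | alternative 1 | (2Z)-2-methyl-5-[2-methyl-1-(trimethylsilyloxy)cyclobutyl]hexa-2,5-dienoyl chloride | C[C@H]1CC[C@]1(O[Si](C)(C)C)C(=C)C/C=C(C)\C(Cl)=O
A2 | alternative 1 | (4S,5S)-4,8-dimethylspiro[4.5]dec-7-ene-1,9-dione | O=C1CC[C@H](C)[C@@]12CC=C(C)C(=O)C2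
A3 | alternative 2 | methyl (2E,6S)-2-methyl-6-(3-oxocyclohex-1-en-1-yl)hept-2-enoate | COC(=O)/C(C)=C/CC[C@H](C)C1=CC(=O)CCC1
A4 | alternative 2 | tricyclic photoadduct: methyl ester on C11 of a cyclobutane (C1, C5, C6, C11) cis-fused to ring A and to the C7 cyclohexanone | COC(=O)[C@]1(C)[C@H]2CC[C@H](C)[C@@]2(CCCC3=O)[C@@H]13
A5 | alternative 3 | 3-(tert-butyldimethylsilyloxy)-2-ethenyl-2,5-dimethyl-2,3,4,5,6,7-hexahydrocyclopenta[b]pyran (silyloxy group trans to the ethenyl group) | C=C[C@@]1(C)OC2=C(C[C@@H]1O[Si](C)(C)C(C)(C)C)[C@@H](C)CC2
A6 | alternative 3 | (4S,5S,9S)-9-(tert-butyldimethylsilyloxy)-4,8-dimethylspiro[4.5]dec-7-en-1-one | O=C1CC[C@H](C)[C@@]12CC=C(C)[C@@H](O[Si](C)(C)C(C)(C)C)C2
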